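(Readings and results are simulated with made-up constants; noise was put on by code.)

If the capture agent is consumed to the end, it takes 30.0% of the substrate charge away from bis adduct and spends that fraction of reagent on the way. I put this point to the meeting on east, west and south.

| flask | substrate | reagent | capture agent | remark | time |
|---|---|---|---|---|---|
| violet | 0.010 M | 0.80 equiv | 2 mM | run made earlier |  |
| amber | 0.010 M | 0.80 equiv | 1.5 mM | run made earlier |  |
| east | 0.010 M | 0.800 equiv | 3.00 mM |  | 2.5 d |
| west | 0.010 M | 1.50 equiv | 3.00 mM |  | 2.5 d |
| south | 0.010 M | 2.50 equiv | 3.00 mM |  | 2.5 d |

- violet (time / h: bis adduct / %): 0.667: 0; 2.00: 2.4; 3.00: 3.6; 5.00: 6.2; 8.00: 10.8; 10.0: 12.6; 12.0: 12.9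
- amber (time / h: bis adduct / %): 0.667: 0.7; 2.00: 2.7; 3.00: 4.1; 5.00: 6.4; 8.00: 10.6; 10.0: 12.1; 12.0: 13.7

(standard deviation of a reading: 0.5 percentage points)

- final bis adduct, as a percentage of the substrate charged, for each flask in turn (east, west, south)

The analyst reported bis adduct after 12.0 h at 12.9% in violet and 13.7% in amber, a difference of 0.8 percentage points against a scatter of 0.5 points. The capture agent's effect, she said, could not be read from those two runs.

I argued, as my own reckoning, for counting instead. Each substrate ending as bis adduct costs two reagent, and each ending as trapped intermediate costs one. That gave 25.0% for east, 60.0% for west and 70.0% for south. I called these figures the ceiling: the lesser of half the reagent left after capture and the substrate left after capture. In south the substrate is the limiting reagent, since the reagent count of 110% is more than the substrate count of 70.0%. Side product lowers the real figure; capture agent left unused lifts it.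

The forecast's author proposed 16.5%, 51% and 85%, judging that “trapping is at most a slow leak”. We parted on south, where the forecast stands higher than my ceiling by 15 points.

The flasks give 15.4% in east, 47.3% in west and 70.1% in south.

substrate + reagent → single product + released group (k = 17.9 M⁻¹ h⁻¹); reagent + single product → bis adduct + released group (k = 17.1 M⁻¹ h⁻¹); single product + capture agent → trapped intermediate (k = 51.6 M⁻¹ h⁻¹); single product → side product (k = 0.0190 h⁻¹) At 2.50 d, south still holds 20.0% of its capture agent charge, while trapped intermediate and side product together come to 29.9% of the substrate. In east, with 2.44% of the capture agent charge left, the ceiling of 25.0% lies 9.6 points above the flask. Bis adduct costs two reagent, so that gap is 19 points of reagent counted on the substrate; side product and single product, one reagent each, stand together in east at 19.7% of the substrate.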